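**Plan**

1. Germacrane numbering is used: C1 (furanone C=O), C2, C3 (furanone C–O), C4=C5 (C15 on C4), C6 (lactone CH–O), C7, C8 (ester carbon), C9, C10 (quaternary C–O with methyl C14), C11–C13 (methylene lactone).
2. Enabling feature: in the furanone ring (ring O, C3, C2, C1, C10) the quaternary C10 holds the ring oxygen next to oxygen-bearing C1. A C3 ketone oxygen leaves exactly this pattern when it opens a trans C1–C10 epoxide of the ten-membered ring at its tertiary carbon, so the first cut is O–C10 (after C1=O back to C1–OH).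
3. Further cuts: C3–C4 (ten-membered ring), C7–C8 (chain to lactone), the C8 ester C–O, the lactone ring (ester C–O and C7=C11), and C1–C2 / C10–C14 of the E alkene.
4. Forward: the butenolide ring is made first by metathesis; a zinc allylation joins the C8–C3 chain and creates the methylene lactone; the C1–C10 alkene is epoxidised; the ten-membered ring is closed at C3–C4 (Ni/Cr); the ketone-on-epoxide closure gives the oxygen bridge, which is oxidised to the furanone.
5. Stereochemistry: C6 from an enzymatic resolution; C7 from C6 (allylation anti to the C6 substituent); C8 from the chair transition state of the allylation followed by Mitsunobu inversion; C1/C10 from a reagent-controlled Shi epoxidation, with C10 inverted in the key step; the 4Z and 1(10)E alkenes from hydroalumination–iodination and carboalumination.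

Key step: step 19

Remark: the zinc allylation of step 12 is assumed to follow the closed chair transition state usual for 3-(bromomethyl)butenolides and to give the 8S alcohol; C8 is therefore inverted in step 13.
Remark: bought reagents 6, 9, 13, 14 and 23 are numbered because they deliver carbon atoms to the target.

**Route**

Step 1
Reactants: 1 2-butyne-1,4-diol
Product: 2 4-[(tert-butyldimethylsilyl)oxy]but-2-yn-1-ol
Conditions: NaH (1.0 equiv), THF, 0 °C; TBSCl (1.0 equiv), 0 °C to rt
Reagents that add atoms: tert-butyldimethylsilyl chloride, C[Si](C)(Cl)C(C)(C)C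
Why: O-silylation of the monosodium alkoxide of a symmetrical diol (Williamson-type monoprotection) should stop at the mono ether and leaves one propargylic hydroxyl to direct step 2; no stereocenter is formed.

Step 2
Reactants: 2 4-[(tert-butyldimethylsilyl)oxy]but-2-yn-1-ol
Product: 4 (Z)-4-[(tert-butyldimethylsilyl)oxy]-3-iodobut-2-en-1-ol, via cyclic alkenylaluminate 3 (not isolated)
Conditions: NaAlH2(OCH2CH2OMe)2 (Red-Al), THF, 0 °C to rt; EtOAc; then I2, THF, −78 °C to 0 °C
Reagents that add atoms: iodine, II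
Why: Alkoxide-directed trans-hydroalumination of the propargylic alcohol places aluminium on the distal alkyne carbon in a five-membered aluminate, and iodinolysis with retention should give the Z iodoalkene in which iodine (the later C3 attachment at C4) is cis to C6.

Step 3
Reactants: 4 (Z)-4-[(tert-butyldimethylsilyl)oxy]-3-iodobut-2-en-1-ol
Product: 5 (Z)-4-[(tert-butyldimethylsilyl)oxy]-3-iodobut-2-enal
Conditions: MnO2 (15 equiv), CH2Cl2, rt, dark
Reagents that add atoms: none
Why: MnO2 oxidation of a primary allylic alcohol is neutral and heterogeneous, so the Z geometry of the β-iodo enal and the silyl ether should be kept.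

Step 4
Reactants: 5 (Z)-4-[(tert-butyldimethylsilyl)oxy]-3-iodobut-2-enal, 6 vinylmagnesium bromide
Product: 7 rac-(Z)-6-[(tert-butyldimethylsilyl)oxy]-5-iodohexa-1,4-dien-3-ol
Conditions: CH2=CHMgBr (1.2 equiv), THF, −78 °C; aq. NH4Cl
Reagents that add atoms: vinylmagnesium bromide 6, C=C[Mg]Br
Why: Grignard 1,2-addition to the enal at low temperature should outrun addition–elimination at the iodine-bearing carbon; C6 is formed without control and is resolved in step 5.

Step 5
Reactants: 7 rac-(Z)-6-[(tert-butyldimethylsilyl)oxy]-5-iodohexa-1,4-dien-3-ol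
Product: 8 (3S,4Z)-6-[(tert-butyldimethylsilyl)oxy]-5-iodohexa-1,4-dien-3-ol
Conditions: immobilised Candida antarctica lipase B (Novozym 435), vinyl acetate (3 equiv), MTBE, 30 °C, run past half conversion; chromatography
Reagents that add atoms: none
Why: Lipase-catalysed kinetic resolution by transesterification should acetylate the R enantiomer (vinyl as the medium group, iodoalkenyl as the large group in the empirical size rule for lipases), so the unreacted S alcohol, which carries the C6 configuration of the target, is recovered.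

Step 6
Reactants: 8 (3S,4Z)-6-[(tert-butyldimethylsilyl)oxy]-5-iodohexa-1,4-dien-3-ol, 9 2-(bromomethyl)prop-2-enoic acid
Product: 10 (3S,4Z)-6-[(tert-butyldimethylsilyl)oxy]-5-iodohexa-1,4-dien-3-yl 2-(bromomethyl)prop-2-enoate
Conditions: DCC (1.3 equiv), DMAP (10 mol %), CH2Cl2, 0 °C
Reagents that add atoms: 2-(bromomethyl)prop-2-enoic acid 9, C=C(CBr)C(=O)O
Why: Steglich esterification acylates the secondary alcohol at oxygen with retention at C6, and at 0 °C with catalytic DMAP the allylic bromide should not be displaced.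

Step 7
Reactants: 10 (3S,4Z)-6-[(tert-butyldimethylsilyl)oxy]-5-iodohexa-1,4-dien-3-yl 2-(bromomethyl)prop-2-enoate
Product: 11 (5S)-3-(bromomethyl)-5-[(1Z)-3-[(tert-butyldimethylsilyl)oxy]-2-iodoprop-1-en-1-yl]furan-2(5H)-one
Conditions: second-generation Grubbs catalyst RuCl2(=CHPh)(H2IMes)(PCy3) (5 mol %), CH2Cl2 (5 mM), 40 °C
Reagents that add atoms: none
Why: Ring-closing metathesis starts at the vinyl group and closes onto the 1,1-disubstituted acrylate to form the five-membered butenolide with loss of ethene; the trisubstituted iodoalkene is inert to the ruthenium carbene and C6 is untouched.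

Step 8
Reactants: 12 4-[(tert-butyldimethylsilyl)oxy]but-1-yne, 13 trimethylaluminium, 14 ethylene oxide
Product: 17 (3E)-6-[(tert-butyldimethylsilyl)oxy]-4-methylhex-3-en-1-ol, via alkenyldimethylalane 15 (not isolated), via lithium alkenylalanate 16 (not isolated)
Conditions: AlMe3 (2 equiv), Cp2ZrCl2 (20 mol %), ClCH2CH2Cl, 0 °C to rt; volatiles removed; n-BuLi (1 equiv), hexane/THF, −78 °C; ethylene oxide, −78 °C to 0 °C; aq. KNaC4H4O6
Reagents that add atoms: trimethylaluminium 13, C[Al](C)C; ethylene oxide 14, C1CO1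
Why: Zirconium-catalysed carboalumination (Negishi) adds methyl and aluminium syn across the terminal alkyne with aluminium on the terminal carbon, and the derived alanate opens ethylene oxide with retention of alkene geometry, which fixes the E C1–C10 alkene with C14, C2 and C3 in place.

Step 9
Reactants: 17 (3E)-6-[(tert-butyldimethylsilyl)oxy]-4-methylhex-3-en-1-ol
Product: 18 tert-butyl{[(3E)-6-[(4-methoxybenzyl)oxy]-3-methylhex-3-en-1-yl]oxy}dimethylsilane
Conditions: NaH, 4-methoxybenzyl chloride, Bu4NI (cat.), THF/DMF, 0 °C to rt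
Reagents that add atoms: 4-methoxybenzyl chloride, COc1ccc(CCl)cc1
Why: Williamson etherification of the primary alkoxide protects the C3 oxygen with a group that can later be removed oxidatively in the presence of the silyl ether and the esters.

Step 10
Reactants: 18 tert-butyl{[(3E)-6-[(4-methoxybenzyl)oxy]-3-methylhex-3-en-1-yl]oxy}dimethylsilane
Product: 19 (3E)-6-[(4-methoxybenzyl)oxy]-3-methylhex-3-en-1-ol
Conditions: Bu4NF, THF, 0 °C to rt
Reagents that add atoms: none
Why: Fluoride-mediated desilylation cleaves only the Si–O bond and frees the C8 hydroxyl.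

Step 11
Reactants: 19 (3E)-6-[(4-methoxybenzyl)oxy]-3-methylhex-3-en-1-ol
Product: 20 (3E)-6-[(4-methoxybenzyl)oxy]-3-methylhex-3-enal
Conditions: Dess–Martin periodinane, NaHCO3, CH2Cl2, 0 °C; used at once
Reagents that add atoms: none
Why: Buffered Dess–Martin oxidation should give the β,γ-unsaturated aldehyde without moving the alkene into conjugation.

Step 12
Reactants: 11 (5S)-3-(bromomethyl)-5-[(1Z)-3-[(tert-butyldimethylsilyl)oxy]-2-iodoprop-1-en-1-yl]furan-2(5H)-one, 20 (3E)-6-[(4-methoxybenzyl)oxy]-3-methylhex-3-enal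
Product: 22 (4R,5S)-5-[(1Z)-3-[(tert-butyldimethylsilyl)oxy]-2-iodoprop-1-en-1-yl]-4-[(1S,3E)-1-hydroxy-6-[(4-methoxybenzyl)oxy]-3-methylhex-3-en-1-yl]-3-methylidenedihydrofuran-2(3H)-one, via allylzinc bromide 21 (not isolated)
Conditions: Zn dust, THF/sat. aq. NH4Cl, 0 °C to rt
Reagents that add atoms: none
Why: Zinc-mediated Barbier allylation: the allylzinc reacts at its ring carbon (SE2') to form C7–C8 on the butenolide face opposite the C6 alkenyl group, which sets C7 trans to C6 and creates the exocyclic methylene, while a closed chair (Zimmerman–Traxler) transition state with the aldehyde chain equatorial should set C8 as the S alcohol, the epimer that step 13 inverts.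

Step 13
Reactants: 22 the 8S hydroxy lactone of step 12, 23 2-methylpropanoic acid
Product: 25 (4R,5S)-5-[(1Z)-3-[(tert-butyldimethylsilyl)oxy]-2-iodoprop-1-en-1-yl]-4-[(1R,3E)-6-[(4-methoxybenzyl)oxy]-3-methyl-1-(2-methylpropanoyloxy)hex-3-en-1-yl]-3-methylidenedihydrofuran-2(3H)-one, via alkoxyphosphonium isobutyrate 24 (not isolated)
Conditions: PPh3, DIAD (betaine pre-formed), 2-methylpropanoic acid, toluene, 0 °C to rt
Reagents that add atoms: 2-methylpropanoic acid 23, CC(C)C(=O)O
Why: Mitsunobu esterification turns the C8 alcohol into an alkoxyphosphonium ion that isobutyrate displaces by SN2 with inversion, so the ester and the 8R configuration arrive in one operation; pre-forming the betaine keeps free PPh3 away from the methylene lactone.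

Step 14
Reactants: 25 the 8R isobutyrate of step 13
Product: 26 (4R,5S)-5-[(1Z)-3-[(tert-butyldimethylsilyl)oxy]-2-iodoprop-1-en-1-yl]-4-[(1R,3E)-6-hydroxy-3-methyl-1-(2-methylpropanoyloxy)hex-3-en-1-yl]-3-methylidenedihydrofuran-2(3H)-one
Conditions: DDQ, CH2Cl2/pH 7 phosphate buffer, 0 °C
Reagents that add atoms: none
Why: Oxidative cleavage of the 4-methoxybenzyl ether by DDQ under buffered conditions should leave the silyl ether, both esters and the alkenes untouched.

Step 15
Reactants: 26 the C3 alcohol of step 14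
Product: 27 (4R,5S)-5-[(1Z)-3-[(tert-butyldimethylsilyl)oxy]-2-iodoprop-1-en-1-yl]-4-[(1R)-2-[(2S,3S)-3-(2-hydroxyethyl)-2-methyloxiran-2-yl]-1-(2-methylpropanoyloxy)ethyl]-3-methylidenedihydrofuran-2(3H)-one
Conditions: L-fructose-derived Shi ketone (mirror image of the usual D-fructose-derived catalyst, 30 mol %), KHSO5 (as Oxone), K2CO3, Bu4NHSO4, Na2B4O7/Na2EDTA buffer, MeCN/CH2(OMe)2/H2O, 0 °C
Reagents that add atoms: potassium peroxymonosulfate, [K+].[O-]S(=O)(=O)OO
Why: Shi asymmetric epoxidation: the chiral dioxirane transfers oxygen through a spiro transition state to one face of the electron-rich E-trisubstituted C1–C10 alkene and should give the (1S,10S) epoxide under reagent control, while the iodoalkene and the conjugated methylene are too electron-poor to react.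

Step 16
Reactants: 27 the (1S,10S) epoxy alcohol of step 15
Product: 28 (4R,5S)-5-[(1Z)-3-[(tert-butyldimethylsilyl)oxy]-2-iodoprop-1-en-1-yl]-4-[(1R)-2-[(2S,3S)-2-methyl-3-(2-oxoethyl)oxiran-2-yl]-1-(2-methylpropanoyloxy)ethyl]-3-methylidenedihydrofuran-2(3H)-one
Conditions: Dess–Martin periodinane, NaHCO3, CH2Cl2, 0 °C; used at once
Reagents that add atoms: none
Why: Buffered Dess–Martin oxidation gives the β,γ-epoxy aldehyde without the base that would open the epoxide by β-elimination.

Step 17
Reactants: 28 the epoxy aldehyde of step 16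
Product: 30 (1S,4Z,6R,7R,8R,10S)-15-[(tert-butyldimethylsilyl)oxy]-1,10-epoxy-3-hydroxy-8-(2-methylpropanoyloxy)germacra-4,11(13)-dien-12,6-olide as a mixture of C3 epimers, via alkenylchromium dichloride 29 (not isolated)
Conditions: CrCl2 (10 equiv), NiCl2 (10 mol %), degassed DMSO, rt, slow addition to 1 mM
Reagents that add atoms: none
Why: Nozaki–Hiyama–Kishi reaction: zerovalent nickel inserts into the alkenyl C–I bond, transmetalation gives an alkenyl species of trivalent chromium that adds to the aldehyde with retention of the Z alkene, and high dilution favours closure of the ten-membered ring; the epoxide, lactone and ester tolerate the neutral chromium salts, and the uncontrolled C3 carbinol is erased in step 18.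

Step 18
Reactants: 30 the macrocyclic epoxy alcohol of step 17
Product: 31 (1S,4Z,6R,7R,8R,10S)-15-[(tert-butyldimethylsilyl)oxy]-1,10-epoxy-8-(2-methylpropanoyloxy)-3-oxogermacra-4,11(13)-dien-12,6-olide
Conditions: Dess–Martin periodinane, NaHCO3, CH2Cl2, 0 °C to rt
Reagents that add atoms: none
Why: Dess–Martin oxidation of the allylic alcohol converts both C3 epimers into the one enone under conditions too mild to isomerise the β,γ-epoxy ketone.

Step 19
Reactants: 31 the macrocyclic 1,10-epoxy 3-ketone of step 18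
Product: 33 (1S,4Z,6R,7R,8R,10R)-15-[(tert-butyldimethylsilyl)oxy]-3,10-epoxy-1-hydroxy-8-(2-methylpropanoyloxy)germacra-2,4,11(13)-trien-12,6-olide, via bicyclic oxocarbenium ion 32 (not isolated)
Conditions: BF3·OEt2 (0.3 equiv), CH2Cl2, −78 °C; Et3N quench
Reagents that add atoms: none
Why: Proposed new method: BF3 binds the epoxide oxygen and weakens the C10–O bond at the tertiary carbon, the C3 carbonyl oxygen (joined to C10 through C2 and C1) attacks C10 from the side opposite the leaving oxygen to give the bicyclic oxocarbenium ion 32, and loss of a C2 proton then forms the C2=C3 enol ether and frees the C1 alcohol; the closest known reaction type is the acid-catalysed cyclisation of acyclic β,γ-epoxy ketones to 3-hydroxy-2,3-dihydrofurans and furans, not yet shown inside a medium ring. The five-membered ring (ring O, C3, C2, C1, C10) closes in a 5-endo mode with respect to the epoxide, which is acceptable here because the attacked carbon is tertiary and carries much of the positive charge in the transition state. C10 is the only new stereocenter and is set by inversion of the 10S epoxide carbon to 10R, so it is controlled by the reagent-controlled epoxidation of step 15, while C1 keeps its configuration and its oxygen. The step needs ring closure to outrun hydride shift from C1 (Meinwald rearrangement), proton loss from C9 or C14 and attack by other nucleophiles: the C4–C5 alkene is deactivated as part of the enone, the C8 isobutyrate lies on the same ring face as the epoxide oxygen and cannot reach the rear of C10, and a substoichiometric Lewis acid at −78 °C keeps the cation paired with its alkoxide. Because C10 has no hydrogen the product cannot aromatise to a furan and should stop at the dihydrofuranol.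

Step 20
Reactants: 33 the bridged dihydrofuranol of step 19
Product: 34 (4Z,6R,7R,8R,10R)-15-[(tert-butyldimethylsilyl)oxy]-3,10-epoxy-8-(2-methylpropanoyloxy)-1-oxogermacra-2,4,11(13)-trien-12,6-olide
Conditions: MnO2, CH2Cl2, rt
Reagents that add atoms: none
Why: MnO2 oxidation of the C1 alcohol, which is allylic to the C2=C3 enol ether, should give the vinylogous ester of the 3(2H)-furanone under neutral conditions that spare the acid-sensitive dienol ether.

Step 21
Reactants: 34 the silyl-protected furanone of step 20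
Product: 35 (4Z,6R,7R,8R,10R)-3,10-epoxy-15-hydroxy-8-(2-methylpropanoyloxy)-1-oxogermacra-2,4,11(13)-trien-12,6-olide (CNP0176924.3)
Conditions: HF·pyridine, pyridine, THF, 0 °C
Reagents that add atoms: none
Why: Fluoride-mediated desilylation with buffered HF·pyridine removes the primary silyl ether without base, so the methylene lactone, the ester and the furanone should survive.

**Compound list**

1 | 2-butyne-1,4-diol | OCC#CCO | starting material
2 | 4-[(tert-butyldimethylsilyl)oxy]but-2-yn-1-ol | OCC#CCO[Si](C)(C)C(C)(C)C | intermediate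
3 | sodium cyclic alkenylaluminate (five-membered 1,2-oxaaluminole ate complex: Al bound to the alkoxide oxygen, to the alkene carbon bearing CH2OTBS and to two 2-methoxyethoxy groups) | [Na+].COCCO[Al-]1(OCCOC)OCC=C1CO[Si](C)(C)C(C)(C)C | intermediate
4 | (Z)-4-[(tert-butyldimethylsilyl)oxy]-3-iodobut-2-en-1-ol | OC/C=C(/CO[Si](C)(C)C(C)(C)C)I | intermediate
5 | (Z)-4-[(tert-butyldimethylsilyl)oxy]-3-iodobut-2-enal | O=C/C=C(/CO[Si](C)(C)C(C)(C)C)I | intermediate
6 | vinylmagnesium bromide | C=C[Mg]Br | starting material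
7 | rac-(Z)-6-[(tert-butyldimethylsilyl)oxy]-5-iodohexa-1,4-dien-3-ol | C=CC(O)/C=C(/CO[Si](C)(C)C(C)(C)C)I | intermediate
8 | (3S,4Z)-6-[(tert-butyldimethylsilyl)oxy]-5-iodohexa-1,4-dien-3-ol | C=C[C@H](O)/C=C(/CO[Si](C)(C)C(C)(C)C)I | intermediate
9 | 2-(bromomethyl)prop-2-enoic acid | C=C(CBr)C(=O)O | starting material
10 | (3S,4Z)-6-[(tert-butyldimethylsilyl)oxy]-5-iodohexa-1,4-dien-3-yl 2-(bromomethyl)prop-2-enoate | C=C[C@H](OC(=O)C(=C)CBr)/C=C(/CO[Si](C)(C)C(C)(C)C)I | intermediate
11 | (5S)-3-(bromomethyl)-5-[(1Z)-3-[(tert-butyldimethylsilyl)oxy]-2-iodoprop-1-en-1-yl]furan-2(5H)-one | BrCC1=C[C@@H](/C=C(/CO[Si](C)(C)C(C)(C)C)I)OC1=O | intermediate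
12 | 4-[(tert-butyldimethylsilyl)oxy]but-1-yne | C#CCCO[Si](C)(C)C(C)(C)C | starting material
13 | trimethylaluminium | C[Al](C)C | starting material
14 | ethylene oxide | C1CO1 | starting material
15 | [(1E)-4-[(tert-butyldimethylsilyl)oxy]-2-methylbut-1-en-1-yl]dimethylalane | C[Al](C)/C=C(C)/CCO[Si](C)(C)C(C)(C)C | intermediate
16 | lithium butyl[(1E)-4-[(tert-butyldimethylsilyl)oxy]-2-methylbut-1-en-1-yl]dimethylalanate | [Li+].CCCC[Al-](C)(C)/C=C(C)/CCO[Si](C)(C)C(C)(C)C | intermediate
17 | (3E)-6-[(tert-butyldimethylsilyl)oxy]-4-methylhex-3-en-1-ol | OCC/C=C(C)/CCO[Si](C)(C)C(C)(C)C | intermediate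
18 | tert-butyl{[(3E)-6-[(4-methoxybenzyl)oxy]-3-methylhex-3-en-1-yl]oxy}dimethylsilane | COc1ccc(COCC/C=C(C)/CCO[Si](C)(C)C(C)(C)C)cc1 | intermediate
19 | (3E)-6-[(4-methoxybenzyl)oxy]-3-methylhex-3-en-1-ol | COc1ccc(COCC/C=C(C)/CCO)cc1 | intermediate
20 | (3E)-6-[(4-methoxybenzyl)oxy]-3-methylhex-3-enal | COc1ccc(COCC/C=C(C)/CC=O)cc1 | intermediate
21 | {[(5S)-5-[(1Z)-3-[(tert-butyldimethylsilyl)oxy]-2-iodoprop-1-en-1-yl]-2-oxo-2,5-dihydrofuran-3-yl]methyl}zinc bromide | Br[Zn]CC1=C[C@@H](/C=C(/CO[Si](C)(C)C(C)(C)C)I)OC1=O | intermediate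
22 | (4R,5S)-5-[(1Z)-3-[(tert-butyldimethylsilyl)oxy]-2-iodoprop-1-en-1-yl]-4-[(1S,3E)-1-hydroxy-6-[(4-methoxybenzyl)oxy]-3-methylhex-3-en-1-yl]-3-methylidenedihydrofuran-2(3H)-one | C=C1C(=O)O[C@H](/C=C(/CO[Si](C)(C)C(C)(C)C)I)[C@H]1[C@@H](O)C/C(C)=C/CCOCc2ccc(OC)cc2 | intermediate
23 | 2-methylpropanoic acid (isobutyric acid) | CC(C)C(=O)O | starting material
24 | alkoxyphosphonium isobutyrate (22 with O–PPh3+ on the carbinol carbon, configuration unchanged, isobutyrate as counter-ion) | C=C1C(=O)O[C@H](/C=C(/CO[Si](C)(C)C(C)(C)C)I)[C@H]1[C@@H](O[P+](c2ccccc2)(c2ccccc2)c2ccccc2)C/C(C)=C/CCOCc2ccc(OC)cc2.CC(C)C(=O)[O-] | intermediate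
25 | (4R,5S)-5-[(1Z)-3-[(tert-butyldimethylsilyl)oxy]-2-iodoprop-1-en-1-yl]-4-[(1R,3E)-6-[(4-methoxybenzyl)oxy]-3-methyl-1-(2-methylpropanoyloxy)hex-3-en-1-yl]-3-methylidenedihydrofuran-2(3H)-one | C=C1C(=O)O[C@H](/C=C(/CO[Si](C)(C)C(C)(C)C)I)[C@H]1[C@H](OC(=O)C(C)C)C/C(C)=C/CCOCc2ccc(OC)cc2 | intermediate
26 | (4R,5S)-5-[(1Z)-3-[(tert-butyldimethylsilyl)oxy]-2-iodoprop-1-en-1-yl]-4-[(1R,3E)-6-hydroxy-3-methyl-1-(2-methylpropanoyloxy)hex-3-en-1-yl]-3-methylidenedihydrofuran-2(3H)-one | C=C1C(=O)O[C@H](/C=C(/CO[Si](C)(C)C(C)(C)C)I)[C@H]1[C@H](OC(=O)C(C)C)C/C(C)=C/CCO | intermediate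
27 | (4R,5S)-5-[(1Z)-3-[(tert-butyldimethylsilyl)oxy]-2-iodoprop-1-en-1-yl]-4-[(1R)-2-[(2S,3S)-3-(2-hydroxyethyl)-2-methyloxiran-2-yl]-1-(2-methylpropanoyloxy)ethyl]-3-methylidenedihydrofuran-2(3H)-one | C=C1C(=O)O[C@H](/C=C(/CO[Si](C)(C)C(C)(C)C)I)[C@H]1[C@H](OC(=O)C(C)C)C[C@]2(C)O[C@H]2CCO | intermediate
28 | (4R,5S)-5-[(1Z)-3-[(tert-butyldimethylsilyl)oxy]-2-iodoprop-1-en-1-yl]-4-[(1R)-2-[(2S,3S)-2-methyl-3-(2-oxoethyl)oxiran-2-yl]-1-(2-methylpropanoyloxy)ethyl]-3-methylidenedihydrofuran-2(3H)-one | C=C1C(=O)O[C@H](/C=C(/CO[Si](C)(C)C(C)(C)C)I)[C@H]1[C@H](OC(=O)C(C)C)C[C@]2(C)O[C@H]2CC=O | intermediate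
29 | alkenylchromium dichloride (28 with CrCl2 of trivalent chromium in place of iodine at C4, Z geometry kept) | C=C1C(=O)O[C@H](/C=C(/CO[Si](C)(C)C(C)(C)C)[Cr](Cl)Cl)[C@H]1[C@H](OC(=O)C(C)C)C[C@]2(C)O[C@H]2CC=O | intermediate
30 | (1S,4Z,6R,7R,8R,10S)-15-[(tert-butyldimethylsilyl)oxy]-1,10-epoxy-3-hydroxy-8-(2-methylpropanoyloxy)germacra-4,11(13)-dien-12,6-olide (C3 epimers) | C=C1C(=O)O[C@@H]2/C=C(/CO[Si](C)(C)C(C)(C)C)C(O)C[C@@H]3O[C@@]3(C)C[C@@H](OC(=O)C(C)C)[C@@H]12 | intermediate
31 | (1S,4Z,6R,7R,8R,10S)-15-[(tert-butyldimethylsilyl)oxy]-1,10-epoxy-8-(2-methylpropanoyloxy)-3-oxogermacra-4,11(13)-dien-12,6-olide | C=C1C(=O)O[C@@H]2/C=C(/CO[Si](C)(C)C(C)(C)C)C(=O)C[C@@H]3O[C@@]3(C)C[C@@H](OC(=O)C(C)C)[C@@H]12 | intermediate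
32 | bicyclic oxocarbenium ion (C3=O+–C10 in the five-membered ring O, C3, C2, C1, C10; C1 oxygen bound to BF3; zwitterion) | C=C1C(=O)O[C@@H]2/C=C(/CO[Si](C)(C)C(C)(C)C)C3=[O+][C@](C)(C[C@@H](OC(=O)C(C)C)[C@@H]12)[C@@H](O[B-](F)(F)F)C3 | intermediate
33 | (1S,4Z,6R,7R,8R,10R)-15-[(tert-butyldimethylsilyl)oxy]-3,10-epoxy-1-hydroxy-8-(2-methylpropanoyloxy)germacra-2,4,11(13)-trien-12,6-olide | C=C1C(=O)O[C@@H]2/C=C(/CO[Si](C)(C)C(C)(C)C)C3=C[C@H](O)[C@@](C)(C[C@@H](OC(=O)C(C)C)[C@@H]12)O3 | intermediate
34 | (4Z,6R,7R,8R,10R)-15-[(tert-butyldimethylsilyl)oxy]-3,10-epoxy-8-(2-methylpropanoyloxy)-1-oxogermacra-2,4,11(13)-trien-12,6-olide | C=C1C(=O)O[C@@H]2/C=C(/CO[Si](C)(C)C(C)(C)C)C3=CC(=O)[C@@](C)(C[C@@H](OC(=O)C(C)C)[C@@H]12)O3 | intermediate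
35 | (4Z,6R,7R,8R,10R)-3,10-epoxy-15-hydroxy-8-(2-methylpropanoyloxy)-1-oxogermacra-2,4,11(13)-trien-12,6-olide (CNP0176924.3) | C=C1C(=O)O[C@@H]2/C=C(/CO)C3=CC(=O)[C@@](C)(C[C@@H](OC(=O)C(C)C)[C@@H]12)O3 | target

**Step count and risks**

Total steps: 21. Longest linear sequence: 17 steps (steps 1–7 and 12–21, from 2-butyne-1,4-diol); the aldehyde branch (steps 8–11) joins at step 12.

Steps most likely to fail:

1. Step 19 (key step, new method). The cation at C10 may be diverted before the ketone oxygen closes the ring: hydride shift from C1, proton loss to an allylic alcohol, or later ionisation of the allylic C1 alcohol of the product. The fallback makes the bridge one oxidation level lower by known chemistry and sets out from the macrocyclic epoxy alcohol 30. Catalytic camphorsulfonic acid in CH2Cl2 at 0 °C lets the C3 hydroxyl open the epoxide at tertiary C10 with inversion (5-endo cyclisation of a hydroxy trisubstituted epoxide), giving the bridged tetrahydrofuranol F1 from the C3 epimer that can reach C10. Dess–Martin oxidation of the C1 alcohol gives the tetrahydrofuran-3-one F2. TMSOTf/Et3N gives the trimethylsilyl enol ether F3, and Pd(OAc)2 in MeCN (Saegusa–Ito dehydrogenation) introduces the C2=C3 double bond, which rejoins the route at furanone 34.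

2. Step 17. Intermolecular coupling and reduction of the C–I bond may compete with closure of the strained ten-membered ring, and the β,γ-epoxy aldehyde may degrade (β-elimination, halide opening) during the slow addition. The fallback closes the ring before the epoxide exists and sets out from alcohol 26. Dess–Martin oxidation gives the triene aldehyde F4, the nickel/chromium coupling closes the more flexible chain to the macrocyclic dienol F5, and Dess–Martin oxidation gives the dienone F6. The C1–C10 alkene of F6 is then epoxidised on the ring (chiral dioxirane as in step 15, or m-chloroperbenzoic acid with NaHCO3 if the ring conformer alone exposes the required face), which rejoins the route at 31. The facial outcome on the ring would have to be assigned.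

3. Step 13. The activated C8 alcohol may eliminate toward a conjugated diene, or be acylated without inversion at this hindered carbinol. The fallback avoids inversion by making the 8R alcohol directly and sets out from bromolactone 11. Zn and Bu3SnCl in THF/aq. NH4Cl give the allylstannane F7. BF3·OEt2-promoted addition of F7 to aldehyde 20 in CH2Cl2 at −78 °C goes through an open antiperiplanar transition state (syn-selective, as for crotylstannanes) and should give the 8R alcohol F8, again with C7 trans to C6. Isobutyric anhydride, DMAP and pyridine acylate F8 with retention, which rejoins the route at 25.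

**Further compounds**

F1 | step 19 | (1S,3R,4Z,6R,7R,8R,10R)-15-[(tert-butyldimethylsilyl)oxy]-3,10-epoxy-1-hydroxy-8-(2-methylpropanoyloxy)germacra-4,11(13)-dien-12,6-olide | C=C1C(=O)O[C@@H]2/C=C(/CO[Si](C)(C)C(C)(C)C)[C@H]3C[C@H](O)[C@@](C)(C[C@@H](OC(=O)C(C)C)[C@@H]12)O3
F2 | step 19 | (3R,4Z,6R,7R,8R,10R)-15-[(tert-butyldimethylsilyl)oxy]-3,10-epoxy-8-(2-methylpropanoyloxy)-1-oxogermacra-4,11(13)-dien-12,6-olide | C=C1C(=O)O[C@@H]2/C=C(/CO[Si](C)(C)C(C)(C)C)[C@H]3CC(=O)[C@@](C)(C[C@@H](OC(=O)C(C)C)[C@@H]12)O3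
F3 | step 19 | trimethylsilyl enol ether of F2 (C1–OSiMe3, C1=C2) | C=C1C(=O)O[C@@H]2/C=C(/CO[Si](C)(C)C(C)(C)C)[C@H]3C=C(O[Si](C)(C)C)[C@@](C)(C[C@@H](OC(=O)C(C)C)[C@@H]12)O3
F4 | step 17 | (4R,5S)-5-[(1Z)-3-[(tert-butyldimethylsilyl)oxy]-2-iodoprop-1-en-1-yl]-4-[(1R,3E)-3-methyl-1-(2-methylpropanoyloxy)-6-oxohex-3-en-1-yl]-3-methylidenedihydrofuran-2(3H)-one | C=C1C(=O)O[C@H](/C=C(/CO[Si](C)(C)C(C)(C)C)I)[C@H]1[C@H](OC(=O)C(C)C)C/C(C)=C/CC=O
F5 | step 17 | (1(10)E,4Z,6R,7R,8R)-15-[(tert-butyldimethylsilyl)oxy]-3-hydroxy-8-(2-methylpropanoyloxy)germacra-1(10),4,11(13)-trien-12,6-olide (C3 epimers) | C=C1C(=O)O[C@@H]2/C=C(/CO[Si](C)(C)C(C)(C)C)C(O)C/C=C(C)/C[C@@H](OC(=O)C(C)C)[C@@H]12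
F6 | step 17 | (1(10)E,4Z,6R,7R,8R)-15-[(tert-butyldimethylsilyl)oxy]-8-(2-methylpropanoyloxy)-3-oxogermacra-1(10),4,11(13)-trien-12,6-olide | C=C1C(=O)O[C@@H]2/C=C(/CO[Si](C)(C)C(C)(C)C)C(=O)C/C=C(C)/C[C@@H](OC(=O)C(C)C)[C@@H]12
F7 | step 13 | (5S)-5-[(1Z)-3-[(tert-butyldimethylsilyl)oxy]-2-iodoprop-1-en-1-yl]-3-[(tributylstannyl)methyl]furan-2(5H)-one | CCCC[Sn](CCCC)(CCCC)CC1=C[C@@H](/C=C(/CO[Si](C)(C)C(C)(C)C)I)OC1=O
F8 | step 13 | (4R,5S)-5-[(1Z)-3-[(tert-butyldimethylsilyl)oxy]-2-iodoprop-1-en-1-yl]-4-[(1R,3E)-1-hydroxy-6-[(4-methoxybenzyl)oxy]-3-methylhex-3-en-1-yl]-3-methylidenedihydrofuran-2(3H)-one | C=C1C(=O)O[C@H](/C=C(/CO[Si](C)(C)C(C)(C)C)I)[C@H]1[C@H](O)C/C(C)=C/CCOCc2ccc(OC)cc2
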